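## Retrosynthetic overview
1. The last bond made is the biaryl C2–C4' bond. It comes from Suzuki coupling of a benzofuran-2-boronate (C–H borylation of 7-geranylbenzofuran-6-ol) with a chiral 4-bromo-2,3-dihydrobenzofuran.
2. The dihydrofuran ring closes at its aryl C7a'–O1' bond in a visible-light step. The secondary OH of a chiral diol displaces the neighbouring aryl OMe through the arene radical cation, so the configuration is retained.
3. The C3'–C3a' bond comes from an aryl-copper opening of methyl (R)-glycidate at its CH2. This reagent supplies the only stereocentre. MeMgBr then builds the CMe2OH group.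
4. The geranyl group goes on C7 by ortho C-alkylation of sodium benzofuran-6-olate.
5. Ring order: the dihydrofuran is the only ring built (Step 3). The benzofuran and both benzene rings are purchased.

Assumption: methyl (R)-glycidate (the L-serine-derived enantiomer) and benzofuran-6-ol are taken as commercial starting materials.

## Route

**Step 1**
Reactants: 1, 1-bromo-3,5-dimethoxybenzene
Product: 2, 1-bromo-2-iodo-3,5-dimethoxybenzene
Conditions: NIS (1.05 equiv), MeCN, 23 °C, dark
Reagents that add atoms: N-iodosuccinimide, O=C1CCC(=O)N1I
Why: Electrophilic aromatic iodination goes to C2, which is ortho and para to the two OMe groups, because the alternative C4 site between the two OMe groups is more hindered.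

**Step 2** (one flask)
Reactants: 2, 1-bromo-2-iodo-3,5-dimethoxybenzene (1.2 equiv); 3, methyl (R)-oxirane-2-carboxylate
Product: 5, (R)-1-(2-bromo-4,6-dimethoxyphenyl)-3-methylbutane-2,3-diol, formed via 4, methyl (R)-3-(2-bromo-4,6-dimethoxyphenyl)-2-hydroxypropanoate (not isolated)
Conditions: i-PrMgCl·LiCl (1.15 equiv), THF, −30 °C; CuBr·SMe2 (15 mol %), then 3, −30 → −10 °C; then MeMgBr (3.5 equiv), −10 → 0 °C; aq NH4Cl
Reagents that add atoms: methyl (R)-glycidate (3), COC(=O)[C@H]1CO1; methylmagnesium bromide, C[Mg]Br
Why: Selective I/Mg exchange (the o-bromoaryl Grignard is stable below 0 °C), Cu-catalysed SN2 opening of the glycidate at its unsubstituted CH2, and double Grignard addition to the ester alkoxide never touch the C2–O bond, so the purchased (R) centre carries through unchanged.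

**Step 3** (key step)
Reactants: 5, (R)-1-(2-bromo-4,6-dimethoxyphenyl)-3-methylbutane-2,3-diol
Product: 6, 2-[(2R)-4-bromo-6-methoxy-2,3-dihydro-1-benzofuran-2-yl]propan-2-ol
Conditions: 3,6-di-t-Bu-9-mesityl-10-phenylacridinium BF4 (5 mol %), DCE/HFIP 4:1 (0.05 M), N2, 456 nm LEDs, 25–30 °C
Reagents that add atoms: none (MeOH is lost)
Why: Proposed new method: intramolecular alkoxy-for-methoxy exchange by photoredox cation-radical-accelerated SNAr, in which the excited acridinium (E* ≈ +2.1 V vs SCE) oxidises the dimethoxyarene (≈ +1.5 V) to a radical cation whose SOMO is large at both C–OMe carbons and nodal at C–Br, the tethered secondary OH adds in a five-membered closure to the adjacent C–OMe carbon, the ketal-type cyclohexadienyl radical loses MeOH with HFIP assistance, and the product radical cation is reduced by the acridinyl radical (redox-neutral, driven by release of MeOH); the O–C2 bond is never broken so (R) is retained, the hindered tertiary OH would need a slower six-membered closure, and the closest known reaction type is acridinium-catalysed cation-radical SNAr of methoxyarenes with azoles, amines, cyanide or fluoride (and radical-cation C–H alkoxylation of arenes), not yet shown for an aliphatic alcohol nucleophile or for closing a dihydrobenzofuran.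

**Step 4**
Reactants: 6, 2-[(2R)-4-bromo-6-methoxy-2,3-dihydro-1-benzofuran-2-yl]propan-2-ol
Product: 7, (2R)-4-bromo-2-(2-hydroxypropan-2-yl)-2,3-dihydro-1-benzofuran-6-ol
Conditions: NaSEt (4 equiv), DMF, 120 °C; aq citric acid
Reagents that add atoms: none
Why: Thiolate SN2 demethylation attacks only the unhindered O–CH3 and spares the neopentyl-like secondary C2–O, the electron-rich aryl bromide and the tertiary alcohol, and doing it here keeps the harsh step on a robust small fragment.

**Step 5**
Reactants: 8, 1-benzofuran-6-ol; 9, geranyl bromide [(E)-1-bromo-3,7-dimethylocta-2,6-diene]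
Product: 10, 7-[(2E)-3,7-dimethylocta-2,6-dien-1-yl]-1-benzofuran-6-ol
Conditions: NaH (1.05 equiv), toluene, 0 → 23 °C; 9 (1.0 equiv), 23 → 40 °C
Reagents that add atoms: geranyl bromide (9), CC(C)=CCC/C(C)=C/CBr
Why: A heterogeneous sodium phenoxide in a non-polar solvent favours ortho C-alkylation over O-alkylation (SN2, E geometry kept), and C7 beats C5 because the C7 dienone intermediate keeps the furan C3a=C7a π-bond (β-naphthol-type bond fixation).

**Step 6** (one flask)
Reactants: 10, 7-geranyl-1-benzofuran-6-ol (1.3 equiv); 7, (2R)-4-bromo-2-(2-hydroxypropan-2-yl)-2,3-dihydro-1-benzofuran-6-ol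
Product: 12, mulberrofuran X, formed via 11, the 2-(pinacolboryl) derivative of 10 (not isolated)
Conditions: [Ir(OMe)(cod)]2 (1.5 mol %), dtbpy (3 mol %), B2pin2 (1.1 equiv), THF, 50 °C; concentrate; then 7, XPhos Pd G3 (3 mol %), aq K3PO4 (4 equiv), THF, 45 °C
Reagents that add atoms: none remain in 12 (B2pin2, CC1(C)OB(OC1(C)C)B1OC(C)(C)C(C)(C)O1, supplies the Bpin of transient 11)
Why: Ir-catalysed C–H borylation selects the α (C2) C–H of benzofurans, with the phenol masked in situ as O–Bpin and the trisubstituted alkenes inert, and a fast Suzuki–Miyaura coupling outruns protodeboronation while tolerating the free phenols and tertiary alcohol and leaving the stereocentre alone.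

## Compound list
1 | 1-bromo-3,5-dimethoxybenzene | COc1cc(Br)cc(OC)c1 | starting material
2 | 1-bromo-2-iodo-3,5-dimethoxybenzene | COc1cc(Br)c(I)c(OC)c1 | intermediate
3 | methyl (R)-oxirane-2-carboxylate (methyl (R)-glycidate) | COC(=O)[C@H]1CO1 | starting material
4 | methyl (R)-3-(2-bromo-4,6-dimethoxyphenyl)-2-hydroxypropanoate | COC(=O)[C@H](O)Cc1c(Br)cc(OC)cc1OC | intermediate (not isolated)
5 | (R)-1-(2-bromo-4,6-dimethoxyphenyl)-3-methylbutane-2,3-diol | CC(C)(O)[C@H](O)Cc1c(Br)cc(OC)cc1OC | intermediate
6 | 2-[(2R)-4-bromo-6-methoxy-2,3-dihydro-1-benzofuran-2-yl]propan-2-ol | CC(C)(O)[C@H]1Cc2c(Br)cc(OC)cc2O1 | intermediate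
7 | (2R)-4-bromo-2-(2-hydroxypropan-2-yl)-2,3-dihydro-1-benzofuran-6-ol | CC(C)(O)[C@H]1Cc2c(Br)cc(O)cc2O1 | intermediate
8 | 1-benzofuran-6-ol | Oc1ccc2ccoc2c1 | starting material
9 | geranyl bromide | CC(C)=CCC/C(C)=C/CBr | starting material
10 | 7-[(2E)-3,7-dimethylocta-2,6-dien-1-yl]-1-benzofuran-6-ol | CC(C)=CCC/C(C)=C/Cc1c(O)ccc2ccoc12 | intermediate
11 | 7-geranyl-2-(4,4,5,5-tetramethyl-1,3,2-dioxaborolan-2-yl)-1-benzofuran-6-ol | CC(C)=CCC/C(C)=C/Cc1c(O)ccc2cc(B3OC(C)(C)C(C)(C)O3)oc12 | intermediate (not isolated)
12 | mulberrofuran X, (R) | CC(C)=CCC/C(C)=C/Cc1c(O)ccc2cc(-c3cc(O)cc4c3C[C@H](C(C)(C)O)O4)oc12 | target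

## Totals
- **Total step count:** 6 flask operations. Steps 2 and 6 are telescoped, so the count is 8 if every stage is counted separately.
- **Longest linear sequence:** 5 steps (1 → 2 → 5 → 6 → 7 → 12).

## Three steps most likely to fail
1. **Step 3 (proposed new photochemical ring closure).**
   - Risks: benzylic C–C fragmentation or deprotonation of the radical cation, and closure or equilibration through the tertiary OH to the 2,2-dimethylchroman-3-ol.
   - Fallback (known chemistry): start from 3,5-dibromoanisole. LDA then I2 gives 1,3-dibromo-2-iodo-5-methoxybenzene, and Step 2 runs unchanged on it. Close the ring thermally by Pd-catalysed intramolecular aryl bromide/secondary alcohol C–O coupling (Pd(OAc)2, bulky di-tert-butylbiarylphosphine, Cs2CO3, toluene, 70 °C). This coupling retains configuration. The two C–Br bonds are equivalent, so the product is the same compound 6 in the same number of steps.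
2. **Step 5 (C7 geranylation).**
   - Risks: O-alkylation, C5 alkylation or dialkylation.
   - Fallback: build the benzofuran instead of buying it. Treat 1,3-bis(methoxymethoxy)benzene with n-BuLi and geranyl bromide, which alkylates C2 only by directed ortho-metalation. A second ortho-lithiation with I2 and mild MOM removal give 4-iodo-2-geranylresorcinol. Sonogashira coupling and 5-endo-dig heteroannulation with the 4-ethynyl analogue of 7 (from 7 with TMS-acetylene, then K2CO3/MeOH) then deliver 12.
3. **Step 2 (hindered o-bromoaryl copper with a glycidic ester).**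
   - Risks: sluggish epoxide opening, attack on the ester, or aryne formation.
   - Fallback: reverse the order of construction. Convert 3 with MeMgCl at −78 °C into (R)-2-(oxiran-2-yl)propan-2-ol and protect it as the TES ether. Open this ester-free epoxide with the aryllithium and BF3·OEt2 at −78 °C, using the chloro analogue 1-chloro-2-iodo-3,5-dimethoxybenzene, whose o-chloroaryllithium resists aryne collapse. The aryl chloride still couples in Step 6 with XPhos-Pd.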